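## Retrosynthetic overview

1. Final operations are functional-group changes only: C13′ ketone → (E)-C13′(CH3)=C12′H (enol triflate, CH3MgBr), both C3–OH groups removed, both CH2OH groups → CO2H.
2. Central cyclohexene, formed last: catalyst-controlled [4+2] between the (12E)-12,14-diene of the 7-methylidene half and the C14′=C15′ vinyl ketone of the other half (C12–C14′ and C15–C15′ bonds; sets C12 and C14′).
3. Each trans-decalin, formed first and in parallel (ring A then ring B in one operation): Cp2TiCl radical bicyclisation of an acyclic Sharpless epoxide (C4–C5 then C10–C9 bonds). L-(+)-tartrate serves one half, D-(−)-tartrate the mirror-image half.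
4. The 7-methylidene half ends its cascade on an enone (C7 ketone, then Wittig) and carries its diene as a 3-methyl-3-sulfolene. The other half ends by exocyclic-alkene formation and carries a Weinreb amide (→ vinyl ketone).
5. Chains come from (2E,6E)-farnesyl bromide + N-methoxy-N-methylacetamide, and from geranyl chloride + CO + vinylstannane + allylated 3-methyl-3-sulfolene.

Locants: labdane numbering for each C20 half; unprimed = 7-methylidene half (10β-CH3, 5α-H), primed = mirror-image (ent) half; the cyclohexene is C12–C13–C14–C15–C15′–C14′.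

Assumption: the (2R,5R) catalyst of step 14 exposes the face that leads to 12S,14′S; if the sense is the opposite, its (2S,5S) antipode is used with no other change.

## Route

Step 1
Reactants: 1 (2E,6E)-farnesyl bromide; 2 N-methoxy-N-methylacetamide
Product: 3 (4E,8E)-N-methoxy-N,5,9,13-tetramethyltetradeca-4,8,12-trienamide
Conditions: LiN(iPr)2, THF, −78 °C; then 1, −78 → 0 °C
Reagents that add atoms: none
Why: Enolate alkylation (SN2) of the lithium enolate of the Weinreb acetamide by the primary allylic bromide; no stereocentre is formed and both E-alkenes are untouched.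

Step 2
Reactants: 3
Product: 4 (4E,8E,12E)-14-hydroxy-N-methoxy-N,5,9,13-tetramethyltetradeca-4,8,12-trienamide
Conditions: SeO2 (10 mol%), t-BuOOH, salicylic acid (10 mol%), CH2Cl2, 0 °C → rt
Reagents that add atoms: tert-butyl hydroperoxide (CC(C)(C)OO)
Why: Sharpless catalytic SeO2 allylic oxidation (ene reaction, then [2,3]-sigmatropic shift) attacks the most electron-rich terminal trisubstituted alkene at its (E)-methyl group, giving the (E)-allylic alcohol; no stereocentre.

Step 3
Reactants: 4
Product: 5 (4E,8E)-11-[(2R,3R)-3-(hydroxymethyl)-3-methyloxiran-2-yl]-N-methoxy-N,5,9-trimethylundeca-4,8-dienamide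
Conditions: Ti(OiPr)4 (10 mol%), D-(−)-diisopropyl tartrate (12 mol%), t-BuOOH, 4 Å MS, CH2Cl2, −20 °C
Reagents that add atoms: tert-butyl hydroperoxide (CC(C)(C)OO)
Why: Sharpless asymmetric epoxidation touches only the allylic-alcohol alkene; D-(−)-tartrate gives the (2R,3R)-epoxy alcohol (antipode of the (2S,3S) series given by L-(+)-tartrate), which sets the carbinol carbon C3 that controls the whole ent half.

Step 4
Reactants: 5
Product: 6 ent-type decalin diol Weinreb amide with 8(17)-alkene
Conditions: Cp2TiCl2 (2.5 equiv), Mn dust, THF, rt (gives Cp2TiCl); slow addition of 5; then 1 M HCl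
Reagents that add atoms: none
Why: Nugent–RajanBabu epoxide opening by Cp2TiCl, then a biomimetic chair–chair 6-endo/6-endo radical bicyclisation ended by titanium-mediated loss of a C17 hydrogen to the exocyclic 8(17)-alkene; the retained C3 carbinol (R, oxygen equatorial) fixes C5, C9 and C10 (trans-decalin, side chain equatorial), and the planar C4 radical closes with the CH2O[Ti] arm equatorial (modest preference, roughly 3:1 estimated; the 4-epimer is removed by chromatography).

Step 5
Reactants: 6
Product: 7 ent-type decalin diol vinyl ketone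
Conditions: CH2=CHMgBr (4.5 equiv), THF, −78 → 0 °C; cold 1 M HCl
Reagents that add atoms: vinylmagnesium bromide (C=C[Mg]Br)
Why: Weinreb ketone synthesis; the chelated tetrahedral intermediate prevents over-addition and collapses on cold acidic quench to the vinyl ketone, the hydroxyls ride along as magnesium alkoxides and no stereocentre is touched.

Step 6
Reactants: 8 geranyl chloride
Product: 9 (2E,6E)-8-chloro-2,6-dimethylocta-2,6-dien-1-ol
Conditions: SeO2 (10 mol%), t-BuOOH, salicylic acid (10 mol%), CH2Cl2, 0 °C → rt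
Reagents that add atoms: tert-butyl hydroperoxide (CC(C)(C)OO)
Why: Sharpless catalytic SeO2 allylic oxidation; the alkene next to the allylic chloride is deactivated, so only the (E)-methyl of the terminal alkene is oxidised; no stereocentre.

Step 7
Reactants: 9
Product: 10 [(2S,3S)-3-[(3E)-5-chloro-3-methylpent-3-en-1-yl]-2-methyloxiran-2-yl]methanol
Conditions: Ti(OiPr)4 (10 mol%), L-(+)-diisopropyl tartrate (12 mol%), t-BuOOH, 4 Å MS, CH2Cl2, −20 °C
Reagents that add atoms: tert-butyl hydroperoxide (CC(C)(C)OO)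
Why: Sharpless asymmetric epoxidation with L-(+)-tartrate gives the (2S,3S)-epoxy alcohol, the mirror-image series of 5, whose carbinol carbon will set the normal-series decalin.

Step 8
Reactants: 11 3-methyl-2,5-dihydrothiophene 1,1-dioxide; 12 allyl bromide
Product: 13 2-allyl-3-methyl-2,5-dihydrothiophene 1,1-dioxide (racemic)
Conditions: LiN(SiMe3)2 added to 11 + 12, THF/DMPU, −78 °C
Reagents that add atoms: none
Why: Kinetic α-sulfonyl carbanion alkylation (SN2) at C2, the position next to the methyl-bearing alkene carbon, with the electrophile present to outrun ring opening; the new stereocentre is racemic and is erased in step 12.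

Step 9
Reactants: 10
Product: 14 (5E)-8-[(2S,3S)-3-(hydroxymethyl)-3-methyloxiran-2-yl]-6-methylocta-1,5-dien-3-one
Conditions: Pd(PPh3)4 (5 mol%), CO (3 atm), CH2=CHSnBu3, THF, 50 °C
Reagents that add atoms: carbon monoxide ([C-]#[O+]); tributyl(vinyl)stannane (C=C[Sn](CCCC)(CCCC)CCCC)
Why: Stille carbonylative cross-coupling (oxidative addition of the allylic chloride to zerovalent palladium, CO insertion, transmetalation, reductive elimination) gives the allyl vinyl ketone under neutral conditions, with the E-alkene and the epoxy alcohol intact; no new stereocentre.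

Step 10
Reactants: 14; 13
Product: 15 acyclic epoxy enone carrying the sulfolene
Conditions: second-generation Hoveyda–Grubbs catalyst RuCl2(H2IMes)(=CH-C6H4-2-OiPr) (5 mol%), 13 (2 equiv), CH2Cl2, 40 °C
Reagents that add atoms: none
Why: Olefin cross-metathesis between the terminal allyl alkene and the electron-poor vinyl ketone gives the (E)-enone with loss of ethylene; the trisubstituted alkenes, the sulfolene alkene and the epoxide do not react.

Step 11
Reactants: 15
Product: 16 normal-series decalin keto diol carrying the sulfolene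
Conditions: Cp2TiCl2 (3 equiv), Mn dust, THF, rt (gives Cp2TiCl); slow addition of 15; then 1 M HCl
Reagents that add atoms: none
Why: Proposed new method: Cp2TiCl opens the epoxide to the tertiary C4 radical (Nugent–RajanBabu), which adds 6-endo to the electron-rich C5=C10 alkene; the nucleophilic C10 radical then adds 6-endo to the enone β-carbon C9 (polarity-matched), and a second Cp2TiCl reduces the α-keto radical to a titanium enolate that is protonated on work-up. The closest known reactions are titanocene epoxy-polyene bicyclisations and titanocene epoxide–enone radical cyclisations. The C3 carbinol (S, equatorial) fixes C5, C10 and C9 through the chair–chair transition state (trans-decalin, C11 equatorial from the E-enone), and C4 closes with CH2O[Ti] equatorial (modest preference; 4-epimer removed).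

Step 12
Reactants: 16
Product: 17 (3S,4R,5R,9S,10R,12E)-3,18-dihydroxy-17-norlabda-12,14-dien-7-one
Conditions: NaHCO3, toluene, 115 °C
Reagents that add atoms: none
Why: Cheletropic extrusion of SO2 (retro-[4+1]) from the 3-sulfolene is disrotatory with the C2 substituent turning outward, so only the (12E)-diene forms and the racemic sulfolene stereocentre disappears.

Step 13
Reactants: 17
Product: 18 (3S,4R,5R,9S,10R,12E)-7-methylidene-17-norlabda-12,14-diene-3,18-diol
Conditions: Ph3PCH3Br, KOtBu (4 equiv each), THF, 0 °C → rt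
Reagents that add atoms: methyltriphenylphosphonium bromide (C[P+](c1ccccc1)(c1ccccc1)c1ccccc1.[Br-])
Why: Wittig methylenation of the unhindered C7 ketone; C9 is β to the carbonyl and cannot epimerise, and the alkoxides and the diene are inert.

Step 14
Reactants: 18; 7
Product: 19 keto tetraol (cis-cyclohexene adduct; 12S,14′S)
Conditions: (2R,5R)-5-benzyl-3-methyl-2-(5-methylfuran-2-yl)imidazolidin-4-one·HClO4 (20 mol%), 7 (1.5 equiv), EtOH/H2O 95:5, 0 °C
Reagents that add atoms: none
Why: Iminium-ion (LUMO-lowering) organocatalytic Diels–Alder reaction: only the vinyl ketone is activated, so 18 can only act as the diene; the acyl-bearing carbon bonds to the substituted diene terminus C12 ("ortho" rule for 1-substituted dienes), the endo transition state puts C11 and the acyl group cis, and the catalyst blocks one face of the iminium ion, fixing C12 and C14′ as S,S whatever the remote decalins.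

Step 15
Reactants: 19
Product: 21 Z-enol triflate of the persilylated ketone, via tetrakis(trimethylsilyl) ether 20 (not isolated)
Conditions: Me3SiCl, imidazole, CH2Cl2, 0 °C; then KN(SiMe3)2, THF, −78 °C; PhNTf2, −78 → −20 °C
Reagents that add atoms: chlorotrimethylsilane (C[Si](C)(C)Cl); N-phenylbis(trifluoromethanesulfonimide) (O=S(=O)(N(c1ccccc1)S(=O)(=O)C(F)(F)F)C(F)(F)F)
Why: Silylation masks the four hydroxyls; kinetic deprotonation by the bulky amide base at the less hindered C12′ methylene (not the C14′ methine, so no epimerisation) gives the Z(O)-enolate expected for a ketone with a branched α′-substituent, and O-triflation freezes that geometry.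

Step 16
Reactants: 21
Product: 23 tetraol with the (12′E)-trisubstituted alkene, via tetrakis(trimethylsilyl) ether of the E-alkene 22 (not isolated)
Conditions: Fe(acac)3 (10 mol%), CH3MgBr, THF/NMP, −30 °C; then K2CO3, MeOH, rt
Reagents that add atoms: methylmagnesium bromide (C[Mg]Br)
Why: Iron-catalysed Kumada-type cross-coupling of the alkenyl triflate with CH3MgBr keeps the alkene geometry, turning the Z-enol triflate into the (12′E)-alkene; methanolysis then removes the four silyl ethers.

Step 17
Reactants: 23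
Product: 25 18,18′-diol, via bis(cyclic thionocarbonate) 24 (not isolated)
Conditions: 1,1′-thiocarbonyldiimidazole, DMAP, toluene, 80 °C; then Bu3SnH, AIBN, 110 °C; then 2 M NaOH, THF
Reagents that add atoms: none
Why: Barton–McCombie deoxygenation through the cyclic thionocarbonates of the two 1,3-diols: stannyl radical addition to C=S, β-scission of the C3–O bond (secondary radical favoured over primary C18), hydrogen transfer from Bu3SnH and hydrolysis of the thiolcarbonate leave the two primary alcohols; C3 and C3′ become CH2 and no other stereocentre is involved.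

Step 18
Reactants: 25
Product: 26 CNP0240573.1
Conditions: TEMPO (30 mol%), PhI(OAc)2, MeCN/pH 7 buffer, rt
Reagents that add atoms: water (O)
Why: Oxoammonium (TEMPO) oxidation of both neopentyl primary alcohols through the aldehyde hydrates to the carboxylic acids; the quaternary C4 and C4′ centres cannot epimerise and the alkenes are inert to the oxoammonium salt.

## Compound list

1 | (2E,6E)-farnesyl bromide [(2E,6E)-1-bromo-3,7,11-trimethyldodeca-2,6,10-triene] | CC(C)=CCC/C(C)=C/CC/C(C)=C/CBr | starting material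
2 | N-methoxy-N-methylacetamide | CC(=O)N(C)OC | starting material
3 | (4E,8E)-N-methoxy-N,5,9,13-tetramethyltetradeca-4,8,12-trienamide | CC(C)=CCC/C(C)=C/CC/C(C)=C/CCC(=O)N(C)OC | intermediate
4 | (4E,8E,12E)-14-hydroxy-N-methoxy-N,5,9,13-tetramethyltetradeca-4,8,12-trienamide | OC/C(C)=C/CC/C(C)=C/CC/C(C)=C/CCC(=O)N(C)OC | intermediate
5 | (4E,8E)-11-[(2R,3R)-3-(hydroxymethyl)-3-methyloxiran-2-yl]-N-methoxy-N,5,9-trimethylundeca-4,8-dienamide | OC[C@@]1(C)O[C@@H]1CC/C(C)=C/CC/C(C)=C/CCC(=O)N(C)OC | intermediate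
6 | (3R,4S,5S,9R,10S)-3,18-dihydroxy-N-methoxy-N-methyl-14,15,16-trinorlabd-8(17)-en-13-amide (ent-type trans-decalin: 10α-CH3, 5β-H, 9β-H, equatorial 3-OH and 4-CH2OH) | CON(C)C(=O)CC[C@@H]1C(=C)CC[C@H]2[C@@]1(C)CC[C@@H](O)[C@]2(C)CO | intermediate
7 | (3R,4S,5S,9R,10S)-3,18-dihydroxy-16-norlabda-8(17),14-dien-13-one | C=CC(=O)CC[C@@H]1C(=C)CC[C@H]2[C@@]1(C)CC[C@@H](O)[C@]2(C)CO | intermediate
8 | geranyl chloride [(2E)-1-chloro-3,7-dimethylocta-2,6-diene] | CC(C)=CCC/C(C)=C/CCl | starting material
9 | (2E,6E)-8-chloro-2,6-dimethylocta-2,6-dien-1-ol | OC/C(C)=C/CC/C(C)=C/CCl | intermediate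
10 | [(2S,3S)-3-[(3E)-5-chloro-3-methylpent-3-en-1-yl]-2-methyloxiran-2-yl]methanol | OC[C@]1(C)O[C@H]1CC/C(C)=C/CCl | intermediate
11 | 3-methyl-2,5-dihydrothiophene 1,1-dioxide (3-methyl-3-sulfolene) | CC1=CCS(=O)(=O)C1 | starting material
12 | allyl bromide | C=CCBr | starting material
13 | 2-allyl-3-methyl-2,5-dihydrothiophene 1,1-dioxide (racemic) | C=CCC1C(C)=CCS1(=O)=O | intermediate
14 | (5E)-8-[(2S,3S)-3-(hydroxymethyl)-3-methyloxiran-2-yl]-6-methylocta-1,5-dien-3-one | OC[C@]1(C)O[C@H]1CC/C(C)=C/CC(=O)C=C | intermediate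
15 | (2E,6E)-9-[(2S,3S)-3-(hydroxymethyl)-3-methyloxiran-2-yl]-7-methyl-1-(3-methyl-1,1-dioxo-2,5-dihydrothiophen-2-yl)nona-2,6-dien-4-one (both epimers at the sulfolene carbon) | OC[C@]1(C)O[C@H]1CC/C(C)=C/CC(=O)/C=C/CC1C(C)=CCS1(=O)=O | intermediate
16 | (3S,4R,5R,10R)-3,18-dihydroxy-17-norlabdan-7-one with C12–C15 held as a 3-methyl-3-sulfolene ring (10β-CH3, 5α-H, 9α-H with the side chain equatorial, equatorial 3-OH and 4-CH2OH; both C12 epimers) | O=C1C[C@H](CC3C(C)=CCS3(=O)=O)[C@@]2(C)CC[C@H](O)[C@@](C)(CO)[C@@H]2C1 | intermediate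
17 | (3S,4R,5R,9S,10R,12E)-3,18-dihydroxy-17-norlabda-12,14-dien-7-one | O=C1C[C@H](C/C=C(\C)C=C)[C@@]2(C)CC[C@H](O)[C@@](C)(CO)[C@@H]2C1 | intermediate
18 | (3S,4R,5R,9S,10R,12E)-7-methylidene-17-norlabda-12,14-diene-3,18-diol | C=C1C[C@H](C/C=C(\C)C=C)[C@@]2(C)CC[C@H](O)[C@@](C)(CO)[C@@H]2C1 | intermediate
19 | keto tetraol: (12S,14′S)-cis-cyclohexene adduct; unprimed half as in 18, joined C11–C12; primed half as in 7, its C13′ ketone on C14′ | C=C1C[C@H](C[C@@H]2C(C)=CCC[C@@H]2C(=O)CC[C@@H]2C(=C)CC[C@H]3[C@@]2(C)CC[C@@H](O)[C@]3(C)CO)[C@@]2(C)CC[C@H](O)[C@@](C)(CO)[C@@H]2C1 | intermediate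
20 | 3,18,3′,18′-tetrakis(trimethylsilyl) ether of 19 | C=C1C[C@H](C[C@@H]2C(C)=CCC[C@@H]2C(=O)CC[C@@H]2C(=C)CC[C@H]3[C@@]2(C)CC[C@@H](O[Si](C)(C)C)[C@]3(C)CO[Si](C)(C)C)[C@@]2(C)CC[C@H](O[Si](C)(C)C)[C@@](C)(CO[Si](C)(C)C)[C@@H]2C1 | intermediate (not isolated)
21 | (12′Z)-13′-trifluoromethanesulfonyloxy-12′-ene (enol triflate) of 20 | C=C1C[C@H](C[C@@H]2C(C)=CCC[C@@H]2/C(OS(=O)(=O)C(F)(F)F)=C/C[C@@H]2C(=C)CC[C@H]3[C@@]2(C)CC[C@@H](O[Si](C)(C)C)[C@]3(C)CO[Si](C)(C)C)[C@@]2(C)CC[C@H](O[Si](C)(C)C)[C@@](C)(CO[Si](C)(C)C)[C@@H]2C1 | intermediate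
22 | tetrakis(trimethylsilyl) ether of 23 | C=C1C[C@H](C[C@@H]2C(C)=CCC[C@@H]2/C(C)=C/C[C@@H]2C(=C)CC[C@H]3[C@@]2(C)CC[C@@H](O[Si](C)(C)C)[C@]3(C)CO[Si](C)(C)C)[C@@]2(C)CC[C@H](O[Si](C)(C)C)[C@@](C)(CO[Si](C)(C)C)[C@@H]2C1 | intermediate (not isolated)
23 | 3,18,3′,18′-tetraol with the full C40 skeleton (3S,4R,5R,9S,10R,12S; 3′R,4′S,5′S,9′R,10′S,14′S; 12′E) | C=C1C[C@H](C[C@@H]2C(C)=CCC[C@@H]2/C(C)=C/C[C@@H]2C(=C)CC[C@H]3[C@@]2(C)CC[C@@H](O)[C@]3(C)CO)[C@@]2(C)CC[C@H](O)[C@@](C)(CO)[C@@H]2C1 | intermediate
24 | bis(3,18- and 3′,18′-cyclic thionocarbonate) of 23 | C=C1C[C@H](C[C@@H]2C(C)=CCC[C@@H]2/C(C)=C/C[C@@H]2C(=C)CC[C@H]3[C@@]2(C)CC[C@H]4OC(=S)OC[C@]34C)[C@@]2(C)CC[C@@H]4OC(=S)OC[C@@]4(C)[C@@H]2C1 | intermediate (not isolated)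
25 | 18,18′-diol (4R,5R,9S,10R,12S; 4′S,5′S,9′R,10′S,14′S; 12′E) | C=C1C[C@H](C[C@@H]2C(C)=CCC[C@@H]2/C(C)=C/C[C@@H]2C(=C)CC[C@H]3[C@@]2(C)CCC[C@]3(C)CO)[C@@]2(C)CCC[C@@](C)(CO)[C@@H]2C1 | intermediate
26 | CNP0240573.1, the 18,18′-dioic acid (4R,5R,9S,10R,12S; 4′S,5′S,9′R,10′S,14′S; 12′E) | C=C1C[C@H](C[C@@H]2C(C)=CCC[C@@H]2/C(C)=C/C[C@@H]2C(=C)CC[C@H]3[C@@]2(C)CCC[C@]3(C)C(=O)O)[C@@]2(C)CCC[C@@](C)(C(=O)O)[C@@H]2C1 | target

## Totals, risks and fallbacks

Total steps: 18. Longest linear sequence: 12 steps (8 to 26 through steps 6, 7 and 9–18).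

Step 11 is the least certain. The enone-terminated cascade is untested, the planar C4 radical gives only modest control of the 4-epimer, and Cp2TiCl may reduce the enone. The fallback sets out from 15 and returns at 16. BF3·OEt2 (CH2Cl2, −78 °C) opens the epoxide in a cationic, stereospecific epoxide–alkene monocyclisation; the E-epoxide geometry places CH2OH equatorially and the C10 cation loses a proton, giving the monocyclic methylidene diol F1 (its endocyclic alkene isomers are carried along). Fe(acac)3/PhSiH3 (EtOH, 60 °C) then transfers a hydrogen atom to that alkene, and the tertiary C10 radical closes ring B by 6-endo conjugate addition to the enone, giving 16.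

Step 14 may fail because both partners are bulky and lipophilic for iminium catalysis, and the 2-methyl group of the diene opposes the "ortho" preference. The fallback sets out from 5 and returns at 19. CH2=CHMgBr converts 5 into the acyclic epoxy vinyl ketone F2, a much less hindered dienophile. The same iminium-catalysed cycloaddition with 18 gives the open-chain adduct F3. The Cp2TiCl cascade of step 4 is then run on F3, so that the ent decalin is formed last, giving 19.

Step 15 may fail in the regio- and stereochemistry of enolisation next to the epimerisable C14′ centre in a large substrate. The fallback sets out from 7 and returns at 23. The enol triflate chemistry is moved to the monomer, where only one α-position exists and nothing can epimerise: Me3SiCl/imidazole, KN(SiMe3)2 and PhNTf2 give the silylated dienyl triflate F4. Fe(acac)3/CH3MgBr followed by K2CO3/MeOH gives the natural-type triene diol F5. F5 (in excess) and 18 are then heated (toluene, 110 °C) in an uncatalysed [4+2] dimerisation of the biogenetic type, and 23 is separated from its regio- and face-isomers.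

Further compounds

F1 | step 11 | (3E)-1-[(1R,2R,3S)-3-hydroxy-2-(hydroxymethyl)-2-methyl-6-methylidenecyclohexyl]-5-(3-methyl-1,1-dioxo-2,5-dihydrothiophen-2-yl)pent-3-en-2-one | C=C1CC[C@H](O)[C@@](C)(CO)[C@@H]1CC(=O)/C=C/CC1C(C)=CCS1(=O)=O
F2 | step 14 | (6E,10E)-13-[(2R,3R)-3-(hydroxymethyl)-3-methyloxiran-2-yl]-7,11-dimethyltrideca-1,6,10-trien-3-one | OC[C@@]1(C)O[C@@H]1CC/C(C)=C/CC/C(C)=C/CCC(=O)C=C
F3 | step 14 | (12S,14′S)-cycloadduct of 18 and F2 with the open-chain (2R,3R)-epoxy alcohol arm | C=C1C[C@H](C[C@@H]2C(C)=CCC[C@@H]2C(=O)CC/C=C(C)/CC/C=C(C)/CC[C@H]3O[C@]3(C)CO)[C@@]2(C)CC[C@H](O)[C@@](C)(CO)[C@@H]2C1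
F4 | step 15 | 3,18-bis(trimethylsilyl) ether of the (12Z)-13-trifluoromethanesulfonyloxy-12,14-diene derived from 7 | C=C/C(OS(=O)(=O)C(F)(F)F)=C/C[C@@H]1C(=C)CC[C@H]2[C@@]1(C)CC[C@@H](O[Si](C)(C)C)[C@]2(C)CO[Si](C)(C)C
F5 | step 15 | (3R,4S,5S,9R,10S,12E)-labda-8(17),12,14-triene-3,18-diol | C=C/C(C)=C/C[C@@H]1C(=C)CC[C@H]2[C@@]1(C)CC[C@@H](O)[C@]2(C)CO
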